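**Assumption:** the target SMILES has no stereocentre and the molecule is achiral, so "single enantiomer" is read as the constitution given; no stereocontrol is needed.

## Retrosynthetic overview

1. Target 15 ⇐ global hydrogenolysis of the tetrabenzyl depside 14 ⇐ O-methylation of the 2-OH of 13.
2. The depside aryl C3–O bond of 13 is made by the new step: ortho C–H aroyloxylation of the ring B phenol 7 (as its bromomagnesium phenoxide, ArOMgBr) with the ring A diaroyl peroxide 10. Phenol 7 has only one free ortho C–H, so the site is fixed.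
3. Peroxide 10 ⇐ peroxy acid 9 + acid chloride 8, both from acid 5. Phenol 7 ⇐ 5 by benzyl esterification and chelation-controlled removal of the ortho benzyl ether.
4. Acid 5 ⇐ 5-propylresorcinol 1 by Vilsmeier formylation, benzylation and Pinnick oxidation.
5. No ring is formed: ring A and ring B both come from the same commercial resorcinol 1.

## Route

**Step 1**
Reactants: 1 5-propylbenzene-1,3-diol (divarinol)
Product: 3 2,4-dihydroxy-6-propylbenzaldehyde, via iminium chloride 2 (not isolated)
Conditions: POCl3, DMF, 0 °C→rt; then H2O, 50 °C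
Reagents that add atoms: N,N-dimethylformamide, CN(C)C=O (formyl carbon; NMe2 of 2); water, O (aldehyde oxygen); phosphoryl chloride, O=P(Cl)(Cl)Cl (chloride of 2 only)
Why: Vilsmeier–Haack formylation, in which the chloroiminium ion attacks the ring carbon para to one hydroxyl and ortho to the other (the site between the two hydroxyls is more hindered), as in the orcinol to orcylaldehyde case; no stereocentre.

**Step 2**
Reactants: 3 2,4-dihydroxy-6-propylbenzaldehyde
Product: 4 2,4-bis(benzyloxy)-6-propylbenzaldehyde
Conditions: BnBr (2.5 equiv), K2CO3, DMF, 60 °C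
Reagents that add atoms: benzyl bromide, BrCc1ccccc1
Why: Williamson ether synthesis, where excess bromide in warm DMF also alkylates the hydrogen-bonded 2-OH.

**Step 3**
Reactants: 4 2,4-bis(benzyloxy)-6-propylbenzaldehyde
Product: 5 2,4-bis(benzyloxy)-6-propylbenzoic acid
Conditions: NaClO2, NaH2PO4, 2-methylbut-2-ene, t-BuOH/THF/H2O, rt
Reagents that add atoms: sodium chlorite, [Na+].[O-]Cl=O
Why: Pinnick oxidation, with 2-methylbut-2-ene trapping HOCl so that the electron-rich ring and the benzyl ethers are untouched.

**Step 4**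
Reactants: 5 2,4-bis(benzyloxy)-6-propylbenzoic acid
Product: 6 benzyl 2,4-bis(benzyloxy)-6-propylbenzoate
Conditions: BnBr, K2CO3, DMF, rt
Reagents that add atoms: benzyl bromide, BrCc1ccccc1
Why: SN2 O-alkylation of the carboxylate, which avoids any attack at the hindered carbonyl carbon.

**Step 5**
Reactants: 6 benzyl 2,4-bis(benzyloxy)-6-propylbenzoate
Product: 7 benzyl 4-(benzyloxy)-2-hydroxy-6-propylbenzoate
Conditions: MgBr2·OEt2 (3 equiv), toluene/Et2O, 75 °C; then 1 M HCl
Reagents that add atoms: none
Why: Chelation-controlled Lewis-acid ether cleavage, in which magnesium bridges the ester carbonyl and the ortho ether oxygen and bromide removes that benzyl group by SN2, while the unchelated 4-benzyl ether and the benzyl ester stay.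

**Step 6**
Reactants: 5 2,4-bis(benzyloxy)-6-propylbenzoic acid
Product: 8 2,4-bis(benzyloxy)-6-propylbenzoyl chloride
Conditions: (COCl)2 (1.3 equiv), DMF (cat.), CH2Cl2, 0 °C→rt; evaporate, strip with toluene; used crude
Reagents that add atoms: oxalyl chloride, O=C(Cl)C(=O)Cl
Why: Acid chloride formation through the catalytic Vilsmeier-type chloroiminium species, which is routine for ortho-alkoxy benzoic acids and leaves the benzyl ethers intact at or below room temperature.

**Step 7**
Reactants: 8 2,4-bis(benzyloxy)-6-propylbenzoyl chloride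
Product: 9 2,4-bis(benzyloxy)-6-propylperoxybenzoic acid
Conditions: 30% H2O2 (5 equiv), NaOH (2.2 equiv), MgSO4·7H2O (cat.), 1,4-dioxane/H2O, 0–5 °C; then cold dilute H2SO4 to pH 3, extract into CH2Cl2; used at once
Reagents that add atoms: hydrogen peroxide, OO
Why: Schotten–Baumann perhydrolysis of an acid chloride (the way meta-chloroperoxybenzoic acid is made), in which the small alpha-effect hydroperoxide anion attacks the di-ortho-substituted aroyl chloride faster than hydroxide and the excess of peroxide keeps the peroxycarboxylate from being acylated a second time.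

**Step 8**
Reactants: 9 2,4-bis(benzyloxy)-6-propylperoxybenzoic acid; 8 2,4-bis(benzyloxy)-6-propylbenzoyl chloride
Product: 10 bis[2,4-bis(benzyloxy)-6-propylbenzoyl] peroxide
Conditions: 8 (1.05 equiv), Na2CO3 (aq), THF, 0 °C, dark; extract, keep as a cold toluene solution and use at once
Reagents that add atoms: none
Why: Acylation of a peroxycarboxylate anion by an acid chloride, the standard stepwise assembly of a diacyl peroxide from two defined halves, which works for di-ortho-substituted aroyl chlorides because the attacking peroxy oxygen is unhindered and strongly nucleophilic.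

**Step 9**
Reactants: 7 benzyl 4-(benzyloxy)-2-hydroxy-6-propylbenzoate; 10 bis[2,4-bis(benzyloxy)-6-propylbenzoyl] peroxide
Product: 13 benzyl 3-{[2,4-bis(benzyloxy)-6-propylbenzoyl]oxy}-4-(benzyloxy)-2-hydroxy-6-propylbenzoate, via bromomagnesium phenoxide 11 (not isolated), via acyloxy dienone 12 (not isolated)
Conditions: EtMgBr (1.0 equiv), Et2O/toluene, 0 °C; then 10 (1.2 equiv), toluene, −20 °C→rt, dark; then cold 1 M HCl
Reagents that add atoms: ethylmagnesium bromide, CC[Mg]Br (MgBr of 11 only; the aroyloxy group comes from reactant 10)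
Why: Proposed new method: an ArOMgBr-directed ortho C–H aroyloxylation (electrophilic oxygenation of a phenoxide by a diacyl peroxide) - in toluene the chelated phenoxide 11 binds a carbonyl oxygen of 10 and its only free ortho carbon (C3, also activated by the 4-benzyloxy group) attacks the adjacent peroxide oxygen, breaking the weak O–O bond and expelling the bromomagnesium aroate (ArCO2MgBr) to give dienone 12, which enolises at once to 13 (an initial attack through the phenoxide oxygen followed by a [3,3] shift of the aryl peroxyester would end at the same carbon); acyl transfer to the phenoxide is suppressed because the peroxide carbonyls carry two ortho substituents, para attack at C5 lacks the metal template, and no stereocentre is formed; the closest known reaction types are the ortho-benzoyloxylation of phenols by dibenzoyl peroxide to catechol monobenzoates, the α-benzoyloxylation of enolates and enamines by dibenzoyl peroxide, and the ortho-specific Casnati–Skattebøl reactions of ArOMgX phenoxides, none of which has been used on a salicylate phenoxide with a hindered diaroyl peroxide to make a depside aryl C–O bond.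

**Step 10**
Reactants: 13 benzyl 3-{[2,4-bis(benzyloxy)-6-propylbenzoyl]oxy}-4-(benzyloxy)-2-hydroxy-6-propylbenzoate
Product: 14 benzyl 3-{[2,4-bis(benzyloxy)-6-propylbenzoyl]oxy}-4-(benzyloxy)-2-methoxy-6-propylbenzoate
Conditions: MeI, K2CO3, DMF, 0 °C→rt
Reagents that add atoms: iodomethane, CI
Why: Williamson O-methylation of the only free hydroxyl, the 2-OH whose phenoxide is conjugated with the ortho ester, while the di-ortho-substituted aroyl ester resists migration and cleavage under anhydrous carbonate.

**Step 11**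
Reactants: 14 benzyl 3-{[2,4-bis(benzyloxy)-6-propylbenzoyl]oxy}-4-(benzyloxy)-2-methoxy-6-propylbenzoate
Product: 15 3-[(2,4-dihydroxy-6-propylbenzoyl)oxy]-4-hydroxy-2-methoxy-6-propylbenzoic acid
Conditions: H2 (1 atm), 10% Pd/C, EtOAc, rt
Reagents that add atoms: none
Why: Catalytic hydrogenolysis removes the three benzyl ethers and the benzyl ester in one neutral operation, so the aryl ester stays on O3 and does not migrate to the freed 4-OH.

The acid 5 released in step 9 is recovered by NaHCO3 extraction and returned to step 6.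

## Compound list

1 | 5-propylbenzene-1,3-diol (divarinol) | CCCc1cc(O)cc(O)c1 | starting material
2 | (2,4-dihydroxy-6-propylbenzylidene)dimethyliminium chloride | CCCc1cc(O)cc(O)c1C=[N+](C)C.[Cl-] | intermediate
3 | 2,4-dihydroxy-6-propylbenzaldehyde | CCCc1cc(O)cc(O)c1C=O | intermediate
4 | 2,4-bis(benzyloxy)-6-propylbenzaldehyde | CCCc1cc(OCc2ccccc2)cc(OCc2ccccc2)c1C=O | intermediate
5 | 2,4-bis(benzyloxy)-6-propylbenzoic acid | CCCc1cc(OCc2ccccc2)cc(OCc2ccccc2)c1C(=O)O | intermediate
6 | benzyl 2,4-bis(benzyloxy)-6-propylbenzoate | CCCc1cc(OCc2ccccc2)cc(OCc2ccccc2)c1C(=O)OCc1ccccc1 | intermediate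
7 | benzyl 4-(benzyloxy)-2-hydroxy-6-propylbenzoate | CCCc1cc(OCc2ccccc2)cc(O)c1C(=O)OCc1ccccc1 | intermediate
8 | 2,4-bis(benzyloxy)-6-propylbenzoyl chloride | CCCc1cc(OCc2ccccc2)cc(OCc2ccccc2)c1C(=O)Cl | intermediate
9 | 2,4-bis(benzyloxy)-6-propylperoxybenzoic acid | CCCc1cc(OCc2ccccc2)cc(OCc2ccccc2)c1C(=O)OO | intermediate
10 | bis[2,4-bis(benzyloxy)-6-propylbenzoyl] peroxide | CCCc1cc(OCc2ccccc2)cc(OCc2ccccc2)c1C(=O)OOC(=O)c1c(CCC)cc(OCc2ccccc2)cc1OCc1ccccc1 | intermediate
11 | bromomagnesium 5-(benzyloxy)-2-[(benzyloxy)carbonyl]-3-propylphenoxide | CCCc1cc(OCc2ccccc2)cc(O[Mg]Br)c1C(=O)OCc1ccccc1 | intermediate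
12 | benzyl 5-{[2,4-bis(benzyloxy)-6-propylbenzoyl]oxy}-4-(benzyloxy)-6-oxo-2-propylcyclohexa-1,3-diene-1-carboxylate (racemic, transient keto tautomer of 13) | CCCC1=C(C(=O)OCc2ccccc2)C(=O)C(OC(=O)c2c(CCC)cc(OCc3ccccc3)cc2OCc2ccccc2)C(OCc2ccccc2)=C1 | intermediate
13 | benzyl 3-{[2,4-bis(benzyloxy)-6-propylbenzoyl]oxy}-4-(benzyloxy)-2-hydroxy-6-propylbenzoate | CCCc1cc(OCc2ccccc2)c(OC(=O)c2c(CCC)cc(OCc3ccccc3)cc2OCc2ccccc2)c(O)c1C(=O)OCc1ccccc1 | intermediate
14 | benzyl 3-{[2,4-bis(benzyloxy)-6-propylbenzoyl]oxy}-4-(benzyloxy)-2-methoxy-6-propylbenzoate | CCCc1cc(OCc2ccccc2)c(OC(=O)c2c(CCC)cc(OCc3ccccc3)cc2OCc2ccccc2)c(OC)c1C(=O)OCc1ccccc1 | intermediate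
15 | 3-[(2,4-dihydroxy-6-propylbenzoyl)oxy]-4-hydroxy-2-methoxy-6-propylbenzoic acid | CCCc1cc(O)cc(O)c1C(=O)Oc1c(O)cc(CCC)c(C(=O)O)c1OC | target

## Step count and risks

Total steps: 11. Longest linear sequence: 9 (steps 1, 2, 3, 6, 7, 8, 9, 10, 11; steps 4 and 5 are a two-step branch from 5 to 7).

**Step 9 (the proposed new step).** The salicylate phenoxide may be too weak a nucleophile for the electron-rich peroxide, or oxygenation may occur in part at C5. The fallback uses only known chemistry, sets out from 7 and comes back at 14.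
- Phenol 7 is formylated at its only free ortho position (MgCl2, Et3N, paraformaldehyde, MeCN, reflux) to benzyl 4-(benzyloxy)-3-formyl-2-hydroxy-6-propylbenzoate F1.
- Methylation (MeI, K2CO3, DMF) gives benzyl 4-(benzyloxy)-3-formyl-2-methoxy-6-propylbenzoate F2.
- Dakin-type Baeyer–Villiger oxidation (mCPBA, CH2Cl2) of this aldehyde, which is flanked by two alkoxy groups, gives benzyl 4-(benzyloxy)-3-(formyloxy)-2-methoxy-6-propylbenzoate F3.
- Brief methanolysis (KHCO3, MeOH) frees benzyl 4-(benzyloxy)-3-hydroxy-2-methoxy-6-propylbenzoate F4.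
- Its single hydroxyl is acylated in the classical way with acid chloride 8 from step 6 (Et3N, DMAP, CH2Cl2) to give 14, which goes on to step 11.

**Step 7.** The hindered acid chloride may hydrolyse under aqueous alkali, or the free electron-rich peroxy acid may not survive isolation. The fallback sets out from 5 and comes back at 10, so neither 8 nor free 9 is handled. Acid 5 is activated without chloride or base with 1,1'-carbonyldiimidazole (THF, 40 °C) as 1-[2,4-bis(benzyloxy)-6-propylbenzoyl]-1H-imidazole F5. Anhydrous urea–hydrogen peroxide (0.5 equiv, THF, 0 °C) converts half of it into peroxy acid 9 in the flask, which is acylated at once by the remaining imidazolide to give 10. If 10 itself proves too labile to handle, the fallback to step 9 takes over.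

**Step 5.** The twisted, di-ortho-substituted ester may chelate magnesium poorly, giving slow or unselective debenzylation. The fallback sets out from 3 and comes back at 7. Aldehyde 3 is benzylated only at the unchelated 4-OH (BnBr 1.05 equiv, KHCO3, KI, MeCN, 60 °C) to give 4-(benzyloxy)-2-hydroxy-6-propylbenzaldehyde F6. Pinnick oxidation (NaClO2, NaH2PO4, 2-methylbut-2-ene) gives 4-(benzyloxy)-2-hydroxy-6-propylbenzoic acid F7. Carboxylate-selective alkylation (BnBr 1.0 equiv, KHCO3, DMF, rt) then gives 7.

## Further compounds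

F1 | step 9 | benzyl 4-(benzyloxy)-3-formyl-2-hydroxy-6-propylbenzoate | CCCc1cc(OCc2ccccc2)c(C=O)c(O)c1C(=O)OCc1ccccc1
F2 | step 9 | benzyl 4-(benzyloxy)-3-formyl-2-methoxy-6-propylbenzoate | CCCc1cc(OCc2ccccc2)c(C=O)c(OC)c1C(=O)OCc1ccccc1
F3 | step 9 | benzyl 4-(benzyloxy)-3-(formyloxy)-2-methoxy-6-propylbenzoate | CCCc1cc(OCc2ccccc2)c(OC=O)c(OC)c1C(=O)OCc1ccccc1
F4 | step 9 | benzyl 4-(benzyloxy)-3-hydroxy-2-methoxy-6-propylbenzoate | CCCc1cc(OCc2ccccc2)c(O)c(OC)c1C(=O)OCc1ccccc1
F5 | step 7 | 1-[2,4-bis(benzyloxy)-6-propylbenzoyl]-1H-imidazole | CCCc1cc(OCc2ccccc2)cc(OCc2ccccc2)c1C(=O)n1ccnc1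
F6 | step 5 | 4-(benzyloxy)-2-hydroxy-6-propylbenzaldehyde | CCCc1cc(OCc2ccccc2)cc(O)c1C=O
F7 | step 5 | 4-(benzyloxy)-2-hydroxy-6-propylbenzoic acid | CCCc1cc(OCc2ccccc2)cc(O)c1C(=O)O
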